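**Retrosynthetic overview**

1. The strategy rests on the acyl part: an unbranched C37 chain whose only functional group is the ester carbonyl C1, so that C2–C37 are thirty-six bare saturated carbons made of two identical C18 halves (C2–C19 and C20–C37). The only ring, the para-disubstituted benzene of the tyrosol part, is bought.
2. The C19–C20 bond is traced back to a reductive dimerisation of two molecules of octadecanal 1, which gives hexatriacont-18-ene, taken as its E isomer 2; the Z isomer 3 that accompanies it is not removed.
3. C1–C2 and C1–O are disconnected together: 2, carbon monoxide 4 and O-benzyl tyrosol 5 are joined by chain-walking alkoxycarbonylation, through the terminal alkene 6, to the protected ester 7.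
4. The phenolic O–benzyl bond is cut last: hydrogenolysis of 7 gives the target 8.
5. No ring is formed at any stage.

Key step: step 2

Assumption: the McMurry coupling of an unbranched aliphatic aldehyde is expected to give mainly the E alkene 2 with a smaller share of the Z isomer 3. The two are not separated. Because the palladium hydride of step 2 interconverts them before any carbonylation, 3 is entered in step 2 as a compound that forms in the flask, to which any share carried over from step 1 simply adds.

**Route**

Step 1
Reactants: 1 octadecanal (two molecules are coupled)
Product: 2 (E)-hexatriacont-18-ene
Conditions: TiCl3(DME)1.5, Zn–Cu couple, DME, reflux; then slow addition of 1 in DME, reflux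
Reagents that add atoms: octadecanal (the second molecule of 1), CCCCCCCCCCCCCCCCCC=O
Why: McMurry reductive carbonyl coupling: the low-valent titanium slurry made from TiCl3 and the zinc–copper couple reduces two molecules of the aldehyde to ketyls that pair and then give up both oxygens to titanium, forming the C18=C19 double bond of the alkene (C19–C20 of the later acyl chain), and because a single aldehyde is homocoupled only one constitution can result, the E geometry being expected to predominate.

Step 2
Reactants: 2 (E)-hexatriacont-18-ene (crude, minor Z isomer included); 4 carbon monoxide; 5 2-[4-(benzyloxy)phenyl]ethanol (fourfold excess, to be recovered)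
Product: 7 2-[4-(benzyloxy)phenyl]ethyl heptatriacontanoate, via (Z)-hexatriacont-18-ene 3 (not isolated), via hexatriacont-1-ene 6 (not isolated)
Conditions: Pd(OAc)2 (2 mol%), 1,2-bis(di-tert-butylphosphinomethyl)benzene (10 mol%), MeSO3H (20 mol%), CO (30 bar), toluene, 90 °C, 3–5 d
Reagents that add atoms: none
Why: Pd(OAc)2, the diphosphine and MeSO3H form a cationic divalent palladium hydride that adds to C18=C19 of 2 and, by repeated beta-hydride elimination and re-insertion, first scrambles the geometry (so that the Z alkene 3, whether brought in from step 1 or formed here, belongs to the same pool) and then moves palladium along the chain through all positional isomers as far as the terminal alkene 6 and the primary alkylpalladium derived from it. CO inserts into that palladium–carbon bond to make C1–C2, and the primary hydroxyl of 5 cleaves the acylpalladium to make C1–O and return the hydride. This is the isomerising alkoxycarbonylation known for internal fatty alkenes such as methyl oleate and methyl erucate with the same catalyst, run here with a few equivalents of a primary alcohol in toluene instead of neat methanol. No ring is closed and no stereocentre is created. The step needs linear over branched selectivity, which the two di-tert-butylphosphino groups secure because alcoholysis of a crowded secondary acyl is much slower than that of the linear acyl, so the equilibrating alkyl pool drains through the chain end; the mirror symmetry of the C36 alkene makes both ends equivalent, so that only one C37 ester can form and the E/Z composition of the feed does not matter. The excess of basic diphosphine buffers the sulfonic acid as phosphonium sulfonate and no H2 is present, so the benzyl aryl ether of 5 should pass unchanged.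

Step 3
Reactants: 7 2-[4-(benzyloxy)phenyl]ethyl heptatriacontanoate
Product: 8 2-(4-hydroxyphenyl)ethyl heptatriacontanoate
Conditions: H2 (1 atm), 10% Pd/C, THF–EtOAc, 40 °C
Reagents that add atoms: none
Why: Catalytic hydrogenolysis cleaves the benzylic C–O bond of the aryl benzyl ether, while the ester hangs on a homobenzylic, non-activated C–O bond and the saturated chain offers nothing else to reduce.

**Compound list**

1 | octadecanal | CCCCCCCCCCCCCCCCCC=O | starting material
2 | (E)-hexatriacont-18-ene | CCCCCCCCCCCCCCCCC/C=C/CCCCCCCCCCCCCCCCC | intermediate
3 | (Z)-hexatriacont-18-ene | CCCCCCCCCCCCCCCCC/C=C\CCCCCCCCCCCCCCCCC | intermediate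
4 | carbon monoxide | [C-]#[O+] | starting material
5 | 2-[4-(benzyloxy)phenyl]ethanol | OCCc1ccc(OCc2ccccc2)cc1 | starting material
6 | hexatriacont-1-ene | C=CCCCCCCCCCCCCCCCCCCCCCCCCCCCCCCCCCC | intermediate
7 | 2-[4-(benzyloxy)phenyl]ethyl heptatriacontanoate | CCCCCCCCCCCCCCCCCCCCCCCCCCCCCCCCCCCCC(=O)OCCc1ccc(OCc2ccccc2)cc1 | intermediate
8 | 2-(4-hydroxyphenyl)ethyl heptatriacontanoate | CCCCCCCCCCCCCCCCCCCCCCCCCCCCCCCCCCCCC(=O)OCCc1ccc(O)cc1 | target

Total step count: 3
Longest linear sequence: 3 steps (1 to 2, to 7, to 8)

**Steps most likely to fail**

1. Step 2 (key step). With only a few equivalents of a bulky alcohol, alcoholysis of the linear acylpalladium may be slow. The catalyst could then decay to palladium metal before the seventeen-position walk is complete, or secondary acyls near the chain end could be intercepted and give branched esters. Slow acid-induced loss or migration of the benzyl group is a second risk. The fallback separates the carbonylation from the esterification. It sets out from 2 and 4: the same catalyst in methanol–toluene, with methanol in large excess (CO 30 bar, 90 °C), should give methyl heptatriacontanoate F1. Saponification (KOH, EtOH–THF–H2O, reflux; then HCl) should give heptatriacontanoic acid F2. Steglich esterification of this acid with 5 (DCC, DMAP cat., CH2Cl2–THF, 40 °C) comes back to the route at 7.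

2. Step 1. The reductive coupling may stop at the diol stage if the titanium slurry is not active enough, and the enolisable aldehyde may be lost to aldol condensation or arrive partly oxidised or trimerised. The fallback replaces the reductive dimerisation by a Wittig olefination and sets out from 1. Commercial octadecyltriphenylphosphonium bromide is deprotonated with NaN(SiMe3)2 in THF at 0 °C to octadecylidene(triphenyl)phosphorane F3, which is treated with 1 at 0 °C to room temperature. The unstabilised ylide should give mainly the Z alkene 3 together with some 2. The path comes back to the route at 3 (accompanied by 2), which enters step 2 directly because the geometry is erased there.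

3. Step 3. The hydrogenolysis may stall through poisoning of the Pd/C surface by phosphine traces carried from step 2, or through precipitation of the waxy substrate onto the catalyst. The fallback is an acidolytic debenzylation that needs no heterogeneous catalyst and sets out from 7: CF3CO2H with excess pentamethylbenzene as cation scavenger in CHCl3 at 40 °C should transfer the benzyl group to the scavenger, while the primary alkyl ester should be inert to anhydrous acid. It comes back to the route at 8 and makes no new compound (F0).

Further compounds
F1 | step 2 | methyl heptatriacontanoate | CCCCCCCCCCCCCCCCCCCCCCCCCCCCCCCCCCCCC(=O)OC
F2 | step 2 | heptatriacontanoic acid | CCCCCCCCCCCCCCCCCCCCCCCCCCCCCCCCCCCCC(=O)O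
F3 | step 1 | octadecylidene(triphenyl)phosphorane | CCCCCCCCCCCCCCCCCC=P(c1ccccc1)(c1ccccc1)c1ccccc1
F0 | step 3 | none | none
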